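**Plan**
- Retrosynthesis: remove the 3'-O-acetyl group, then cut the lactone aryl–oxygen bond O1–C8a to give a (Z)-3,3-diarylacrylic acid. Next cut C4–C1' (ring B as an arylboronic acid), then C2–C3 (chloroformate) and the C3–C4 homologation back to an aryl aldehyde.
- Enabling feature: C8a is the only unsubstituted carbon ortho to the side chain on ring A, and ring A (methoxy groups at C5, C7, C8) is the most easily oxidised π-system. Ring A can therefore enter as a 2,4,5-trimethoxyphenyl group without O1, and the O1–C8a bond is made last by anodic C–H/O–H coupling.
- Forward order: ring A aldehyde → C3, then C2 (ynoate) → ring B joined at C4 → acid and ring-B acetate → pyranone ring closed (the only ring formed) → deacetylation.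
- Stereochemistry: the target has no stereocentre. The only stereochemical element on the route is the Z alkene geometry, set by syn-carbocupration/protonolysis in step 3 and consumed in the ring closure.

Key step: step 6

Assumption: the target is achiral (no stereocentre, and the 4-aryl group carries no ortho substituent, so no stable atropisomers); "single enantiomer" is read as the compound itself.

Step 1
Reactants: 1 2,4,5-trimethoxybenzaldehyde
Product: 2 1-(2,2-dibromoethenyl)-2,4,5-trimethoxybenzene
Conditions: CBr4, PPh3, Zn dust, CH2Cl2, rt (ylide preformed); then 1, 0 °C to rt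
Reagents that add atoms: carbon tetrabromide, BrC(Br)(Br)Br
Why: Corey–Fuchs (Ramirez) dibromo-olefination: the ylide Ph3P=CBr2 formed from CBr4, PPh3 and zinc undergoes a Wittig reaction with the aldehyde, which is routine for electron-rich benzaldehydes and neutral enough for the aryl methyl ethers.

Step 2
Reactants: 2 1-(2,2-dibromoethenyl)-2,4,5-trimethoxybenzene, 3 methyl chloroformate
Product: 5 methyl 3-(2,4,5-trimethoxyphenyl)prop-2-ynoate, via lithium (2,4,5-trimethoxyphenyl)acetylide 4 (not isolated)
Conditions: n-BuLi (2.1 equiv), THF, −78 °C; then ClCO2Me (excess), −78 to 0 °C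
Reagents that add atoms: none
Why: Second stage of the Corey–Fuchs alkyne synthesis: bromine–lithium exchange and loss of LiBr with 1,2-hydrogen shift (Fritsch–Buttenberg–Wiechell type) give the alkyne, the second equivalent of n-BuLi deprotonates it to acetylide 4, and C-acylation with the chloroformate gives the ynoate; at −78 °C exchange should outrun metalation of the methoxy-flanked ring position.

Step 3
Reactants: 5 methyl 3-(2,4,5-trimethoxyphenyl)prop-2-ynoate, 6 (3-hydroxy-4-methoxyphenyl)boronic acid
Product: 7 methyl (2Z)-3-(3-hydroxy-4-methoxyphenyl)-3-(2,4,5-trimethoxyphenyl)prop-2-enoate (ring A cis to the ester)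
Conditions: CuOAc (5 mol %), 6 (1.5 equiv), MeOH, 25 °C, Ar
Reagents that add atoms: none
Why: Copper(I)-catalysed hydroarylation of an aryl propiolate with an arylboronic acid in methanol: transmetalation to an aryl–copper species, syn-carbocupration with the aryl delivered to the β-carbon and prompt protonolysis of the α-cuprio ester by the solvent place ring B and the new hydrogen cis, so ring A and the ester end up cis (Z); ortho-alkoxyaryl propiolates are established substrates and the protic medium should make the free phenol harmless.

Step 4
Reactants: 7 methyl (2Z)-3-(3-hydroxy-4-methoxyphenyl)-3-(2,4,5-trimethoxyphenyl)prop-2-enoate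
Product: 8 (2Z)-3-(3-hydroxy-4-methoxyphenyl)-3-(2,4,5-trimethoxyphenyl)prop-2-enoic acid
Conditions: LiOH·H2O (4 equiv), THF/MeOH/H2O, 40 °C, Ar; then 1 M HCl, 0 °C, to pH 3
Reagents that add atoms: lithium hydroxide, [Li+].[OH-]
Why: Saponification (BAc2) of the methyl ester with hydroxide; the β,β-diarylacrylate has no low-energy path for geometric scrambling under base, and cold, mild acidification avoids isomerisation through the benzylic cation.

Step 5
Reactants: 8 (2Z)-3-(3-hydroxy-4-methoxyphenyl)-3-(2,4,5-trimethoxyphenyl)prop-2-enoic acid
Product: 9 (2Z)-3-(3-acetoxy-4-methoxyphenyl)-3-(2,4,5-trimethoxyphenyl)prop-2-enoic acid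
Conditions: Ac2O, pyridine, DMAP (cat.), CH2Cl2, 0 °C to rt; then H2O
Reagents that add atoms: acetic anhydride, CC(=O)OC(C)=O
Why: DMAP-catalysed O-acetylation of the phenol with acetic anhydride; a mixed anhydride at the carboxyl group, should any form, is cleaved in the aqueous quench, and the acetate both masks the phenol and lowers the electron density of ring B for the anodic step.

Step 6
Reactants: 9 (2Z)-3-(3-acetoxy-4-methoxyphenyl)-3-(2,4,5-trimethoxyphenyl)prop-2-enoic acid
Product: 10 4-(3-acetoxy-4-methoxyphenyl)-5,7,8-trimethoxy-2H-chromen-2-one
Conditions: undivided cell, graphite anode, Pt cathode, n-Bu4NPF6 (0.1 M), 2,6-lutidine (0.2 equiv), MeCN/HFIP 4:1, rt, controlled potential at the first anodic wave of 9, about 2.1 F per mol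
Reagents that add atoms: none
Why: Proposed new method: ring A of 9, a 1,2,4-trimethoxy-5-alkenylbenzene, should be the first π-system to lose an electron at the anode (ring B is damped by its acetoxy group), and the carboxylate held cis to it by the Z alkene can then add to the ortho C–H carbon of the radical cation; a second electron transfer and loss of the ring proton restore aromaticity and give the lactone, while protons are reduced to hydrogen at the cathode. The closest known reaction types are the anodic dehydrogenative lactonisation of biaryl-2-carboxylic acids to benzo[c]chromenones and the hypervalent-iodine or photoredox cyclisation of 3,3-diarylacrylic acids to 4-arylcoumarins; the anodic variant on a diarylacrylic acid is the untested part. The pyranone ring closes by 6-endo-trig attack of oxygen on the aryl carbon that becomes C8a, in competition with 5-exo attack at the ipso carbon. No stereocentre is formed, and the alkene geometry fixed in step 3 is what delivers the carboxylate to ring A and not to ring B. The step needs site selectivity for the C–H ortho carbon over the ipso carbon and the methoxy-bearing ortho carbon: addition at either of the latter gives an adduct with no proton to lose, from which the acyloxy group can leave again, whereas the C–H adduct is drained irreversibly by oxidation and deprotonation. Electrolysis at the first anodic wave in a hexafluoroisopropanol medium, stopped near the theoretical charge, should keep the product, whose ring A now carries an acyloxy group and a conjugated lactone, from being oxidised further.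

Step 7
Reactants: 10 4-(3-acetoxy-4-methoxyphenyl)-5,7,8-trimethoxy-2H-chromen-2-one
Product: 11 4-(3-hydroxy-4-methoxyphenyl)-5,7,8-trimethoxy-2H-chromen-2-one (3'-hydroxy-5,7,8,4'-tetramethoxy-4-phenylcoumarin)
Conditions: HCl (cat.), MeOH, 40 °C
Reagents that add atoms: none
Why: Acid-catalysed transesterification (methanolysis) of the aryl acetate to methyl acetate and the free phenol; the aryl methyl ethers are inert and the acidic medium keeps the coumarin lactone closed.

**Compound list**
1 | 2,4,5-trimethoxybenzaldehyde | COc1cc(OC)c(C=O)cc1OC | starting material
2 | 1-(2,2-dibromoethenyl)-2,4,5-trimethoxybenzene | COc1cc(OC)c(C=C(Br)Br)cc1OC | intermediate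
3 | methyl chloroformate | COC(=O)Cl | starting material
4 | lithium (2,4,5-trimethoxyphenyl)acetylide | [Li]C#Cc1cc(OC)c(OC)cc1OC | intermediate (not isolated)
5 | methyl 3-(2,4,5-trimethoxyphenyl)prop-2-ynoate | COC(=O)C#Cc1cc(OC)c(OC)cc1OC | intermediate
6 | (3-hydroxy-4-methoxyphenyl)boronic acid | COc1ccc(B(O)O)cc1O | starting material
7 | methyl (2Z)-3-(3-hydroxy-4-methoxyphenyl)-3-(2,4,5-trimethoxyphenyl)prop-2-enoate | COC(=O)/C=C(\c1cc(OC)c(OC)cc1OC)c1ccc(OC)c(O)c1 | intermediate
8 | (2Z)-3-(3-hydroxy-4-methoxyphenyl)-3-(2,4,5-trimethoxyphenyl)prop-2-enoic acid | OC(=O)/C=C(\c1cc(OC)c(OC)cc1OC)c1ccc(OC)c(O)c1 | intermediate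
9 | (2Z)-3-(3-acetoxy-4-methoxyphenyl)-3-(2,4,5-trimethoxyphenyl)prop-2-enoic acid | OC(=O)/C=C(\c1cc(OC)c(OC)cc1OC)c1ccc(OC)c(OC(C)=O)c1 | intermediate
10 | 4-(3-acetoxy-4-methoxyphenyl)-5,7,8-trimethoxy-2H-chromen-2-one | COc1ccc(-c2cc(=O)oc3c(OC)c(OC)cc(OC)c23)cc1OC(C)=O | intermediate
11 | 4-(3-hydroxy-4-methoxyphenyl)-5,7,8-trimethoxy-2H-chromen-2-one | COc1ccc(-c2cc(=O)oc3c(OC)c(OC)cc(OC)c23)cc1O | target

**Step count**
Total: 7 steps. Longest linear sequence: 7 steps (1 to 11); compounds 3 and 6 are purchased and enter directly.

**Steps most likely to fail**

Step 6 (proposed new method). The carboxylate may add at the ipso carbon of ring A, and the spiro intermediate may then rearrange by a 1,2-shift to a regioisomeric coumarin. The radical cation may also lose its alkene geometry before it cyclises, or the product may be oxidised further at the anode. The fallback gives up the oxidative closure and uses only established chemistry: the benzopyranone is built with O1 already in place and ring B is attached last. It sets out from boronic acid 6 and comes back at target 11. Purchased 2'-hydroxy-3',4',6'-trimethoxyacetophenone (CC(=O)c1c(O)c(OC)c(OC)cc1OC) is condensed with diethyl carbonate (NaH, toluene, reflux) to 4-hydroxy-5,7,8-trimethoxy-2H-chromen-2-one F1. This is converted with Tf2O and Et3N (CH2Cl2, −10 °C) into 5,7,8-trimethoxy-2-oxo-2H-chromen-4-yl trifluoromethanesulfonate F2. Suzuki–Miyaura coupling of F2 with 6 (Pd(PPh3)4, aq. K3PO4, dioxane, 80 °C) should then give 11 directly, the free phenol being tolerated.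

Step 3. Protodeboronation of the electron-rich phenolic boronic acid may outpace carbocupration of the hindered ortho-substituted ynoate, and isomerisation of the alkenylcopper intermediate before protonolysis would erode the geometry. The fallback replaces alkyne hydroarylation by a stereospecific Mizoroki–Heck arylation of a cinnamate; it sets out from aldehyde 1 and comes back at ester 7. Wittig olefination of 1 with methyl (triphenylphosphoranylidene)acetate (toluene, 80 °C) should give methyl (2E)-3-(2,4,5-trimethoxyphenyl)prop-2-enoate F3. Heck coupling of F3 with purchased 5-iodo-2-methoxyphenol (COc1ccc(I)cc1O; Pd(OAc)2, n-Bu4NCl, NaHCO3, DMF, 90 °C) proceeds by syn insertion and syn β-hydride elimination. This places the incoming aryl trans to the ester and leaves ring A cis to it, as in 7.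

Step 2. n-Butyllithium may metalate the ring C–H flanked by two methoxy groups, or add to the chloroformate and to the product ynoate, so that the acetylide is formed or trapped unselectively. The fallback separates alkyne formation from carboxylation and avoids alkyllithium; it sets out from aldehyde 1 and comes back at acetylide 4 and thus at ynoate 5. Seyferth–Gilbert homologation of 1 with the Ohira–Bestmann reagent (dimethyl (1-diazo-2-oxopropyl)phosphonate, K2CO3, MeOH, rt) should give 1-ethynyl-2,4,5-trimethoxybenzene F4. LiHMDS (THF, −78 °C) deprotonates F4 to 4 without touching the ring, and 4 is acylated with 3 as in step 2.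

**Further compounds**
F1 | step 6 | 4-hydroxy-5,7,8-trimethoxy-2H-chromen-2-one | COc1cc(OC)c2c(O)cc(=O)oc2c1OC
F2 | step 6 | 5,7,8-trimethoxy-2-oxo-2H-chromen-4-yl trifluoromethanesulfonate | COc1cc(OC)c2c(OS(=O)(=O)C(F)(F)F)cc(=O)oc2c1OC
F3 | step 3 | methyl (2E)-3-(2,4,5-trimethoxyphenyl)prop-2-enoate | COC(=O)/C=C/c1cc(OC)c(OC)cc1OC
F4 | step 2 | 1-ethynyl-2,4,5-trimethoxybenzene | C#Cc1cc(OC)c(OC)cc1OC
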